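**Plan**

1. Retrosynthesis: the acetate and the silyl ether are adjusted last. The quinone ring is cut at two bonds, ring CH–C(=O) and C(OH)=C(chain), into a four-carbon 2-methoxy enone CH2=C(OMe)–CO–CH2–R and a two-carbon glyoxylate unit carried as ethyl 1,3-dithiane-2-carboxylate. The enone is cut at CO–C(OMe) (amide + 1-methoxyvinyllithium) and at CH2–CH2 (amide enolate + epoxide).
2. Enabling feature: the hydroxyquinone is the oxidised enol form of a cyclohexane-1,2,4-trione. Its triad C(OH)=C(chain)–C(=O) is a 1,3-diketone, and the ring CH lies β (the OMe carbon α) to that same ketone, so one Michael–Claisen annulation closes the carbocycle with OH, OMe, H and chain already in their final places.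
3. Helpers: the dithiane ring makes the future carbonyl carbon a nucleophile and keeps it sp3, and the ring is built one oxidation level low. Both are taken out in step 7 (hydrolysis, tautomerisation, air oxidation).
4. Forward order: C15 epoxide (steps 1–2), C17 hydroxy amide (3), silyl ether (4), enone (5), ring closure (6), quinone (7), desilylation (8), acetate (9).
5. Stereochemistry: the single stereocentre is bought with (R)-epichlorohydrin; all later bonds form at neighbouring CH2 groups or further away, so it is never a reacting or enolisable centre.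

Key step: step 6

Remark: 1,3-diketones and hydroxyquinones are drawn as one tautomer each; the two ring stereocentres of 11–13 are transient and left undefined.

**Step 1**
Reactants: 1 (R)-epichlorohydrin [(2R)-2-(chloromethyl)oxirane]; 2 dodecylmagnesium bromide
Product: 3 (2R)-1-chloropentadecan-2-ol
Conditions: CuI (10 mol%), THF, −40 → 0 °C; aqueous work-up
Reagents that add atoms: none
Why: CuI-catalysed Grignard opening of the epoxide at its unsubstituted CH2 is an SN2 process that is faster than displacement of the primary chloride and does not touch the C–O stereocentre, so the (R)-chlorohydrin should result (copper-catalysed epoxide ring opening).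

**Step 2**
Reactants: 3 (2R)-1-chloropentadecan-2-ol
Product: 4 (2R)-2-tridecyloxirane
Conditions: NaOH, Et2O/H2O, rt
Reagents that add atoms: none
Why: Intramolecular Williamson etherification, in which the alkoxide displaces the neighbouring primary chloride (3-exo-tet) while the stereocentre is not a reacting centre and keeps its configuration.

**Step 3**
Reactants: 4 (2R)-2-tridecyloxirane; 5 4-acetylmorpholine
Product: 6 (4R)-4-hydroxy-1-(morpholin-4-yl)heptadecan-1-one
Conditions: LiN(iPr)2, THF, −78 °C (enolate of 5); then 4, −78 °C → rt; H2O
Reagents that add atoms: none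
Why: Lithium enolates of tertiary amides are nucleophilic enough to open terminal epoxides by SN2 attack at the CH2 carbon (amide enolate alkylation), which gives the γ-hydroxy amide with the carbinol centre unchanged and installs a morpholine amide as the later ketone precursor.

**Step 4**
Reactants: 6 (4R)-4-hydroxy-1-(morpholin-4-yl)heptadecan-1-one
Product: 7 (4R)-4-[(tert-butyldimethylsilyl)oxy]-1-(morpholin-4-yl)heptadecan-1-one
Conditions: TBSCl, imidazole, DMF, rt
Reagents that add atoms: tert-butyldimethylsilyl chloride (TBSCl), CC(C)(C)[Si](C)(C)Cl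
Why: Standard silyl ether formation at a secondary alcohol gives an ether that should tolerate the organolithium, alkoxide and Hg(ClO4)2 steps to come and blocks lactonisation of the γ-hydroxy amide.

**Step 5**
Reactants: 7 (4R)-4-[(tert-butyldimethylsilyl)oxy]-1-(morpholin-4-yl)heptadecan-1-one; 8 methyl vinyl ether (methoxyethene)
Product: 9 (6R)-6-[(tert-butyldimethylsilyl)oxy]-2-methoxynonadec-1-en-3-one
Conditions: 8, t-BuLi, THF/pentane, −78 → 0 °C; then 7, −78 → −20 °C; pH 7 buffer
Reagents that add atoms: none
Why: 1-Methoxyvinyllithium, made by α-lithiation of 8, should add only once to the morpholine amide because the tetrahedral lithium hemiaminal survives until the neutral work-up (ketone synthesis by acyl substitution of a morpholine amide, the logic of the Weinreb ketone synthesis), giving the 2-methoxy enone without affecting the stereocentre.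

**Step 6**
Reactants: 9 (6R)-6-[(tert-butyldimethylsilyl)oxy]-2-methoxynonadec-1-en-3-one; 10 ethyl 1,3-dithiane-2-carboxylate
Product: 12 8-[(2R)-2-[(tert-butyldimethylsilyl)oxy]pentadecyl]-10-methoxy-1,5-dithiaspiro[5.5]undecane-7,9-dione, via Michael adduct 11 (not isolated)
Conditions: KOtBu (1.2 equiv), t-BuOH (2 equiv), THF, −20 °C (slow addition of 9) → 55 °C; then 1 M HCl to pH 3, 0 °C
Reagents that add atoms: none
Why: The potassium salt of 10, a soft acyl-anion equivalent stabilised by the ester and two sulfur atoms, should add 1,4 to the unsubstituted CH2 terminus of the 2-methoxy enone (Michael addition) to give enolate 11; proton transfer through t-BuOH moves the enolate to the CH2 on the other side of the ketone, which then attacks the ester and expels ethoxide (intramolecular Claisen condensation). The closest known reaction type is the consecutive Michael–Claisen annulation of enones with ester-stabilised carbanions that gives cyclohexane-1,3-diones (the dimedone synthesis), and its sequence of acyl-anion addition then acyl transfer parallels the Hauser–Kraus annulation. The six-membered carbocycle closes by enolate C-acylation in the 6-(enolexo)-exo-trig mode, helped by the gem-disubstituted dithiane carbon. The two new ring stereocentres (C8 and C10) are not controlled and need not be, since both become sp2 in step 7, and the side-chain stereocentre is remote and not enolisable. The step needs 1,4- over 1,2-addition, secured by the soft doubly stabilised donor, and the right enolate with C- over O-acylation, secured because only the C-acylated product is drained irreversibly as the stabilised 1,3-diketone enolate while the alternative methoxy-bearing enolate could only close a four-membered ring. The dithiane also keeps the future carbonyl carbon sp3, so the neighbouring CH2 is not acidified and the β-methoxy group cannot be lost by E1cB under the basic conditions.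

**Step 7**
Reactants: 12 8-[(2R)-2-[(tert-butyldimethylsilyl)oxy]pentadecyl]-10-methoxy-1,5-dithiaspiro[5.5]undecane-7,9-dione
Product: 15 3-[(2R)-2-[(tert-butyldimethylsilyl)oxy]pentadecyl]-2-hydroxy-5-methoxycyclohexa-2,5-diene-1,4-dione, via trione 13 (not isolated), via benzenetriol 14 (not isolated)
Conditions: Hg(ClO4)2·3H2O, CaCO3, THF/H2O (5:1), 0 °C → rt; then O2 (1 atm), rt
Reagents that add atoms: water, O
Why: Thiophilic Hg(ClO4)2 hydrolyses the 2-acyl-1,3-dithiane under CaCO3 buffering to trione 13, which is the keto tautomer of a phenol and should aromatise by fast loss of its acidic ring protons (faster than β-loss of methanol) to the electron-rich triol 14, whose autoxidation by O2 gives the para-quinone with the remaining hydroxyl as a vinylogous acid (dithioacetal hydrolysis, keto–enol tautomerisation, hydroquinone autoxidation); the transient ring stereocentres vanish and the silyl ether and side-chain centre are not affected.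

**Step 8**
Reactants: 15 3-[(2R)-2-[(tert-butyldimethylsilyl)oxy]pentadecyl]-2-hydroxy-5-methoxycyclohexa-2,5-diene-1,4-dione
Product: 16 2-hydroxy-3-[(2R)-2-hydroxypentadecyl]-5-methoxycyclohexa-2,5-diene-1,4-dione
Conditions: HF·pyridine, pyridine, THF, 0 °C → rt
Reagents that add atoms: none
Why: Buffered HF·pyridine cleaves the secondary silyl ether by fluoride attack at silicon (desilylation) while the quinone, its vinylogous methyl ester and the stereocentre are left alone, the excess pyridine keeping the medium too weakly acidic for the carbinol to cyclise onto the ring.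

**Step 9**
Reactants: 16 2-hydroxy-3-[(2R)-2-hydroxypentadecyl]-5-methoxycyclohexa-2,5-diene-1,4-dione
Product: 18 (2R)-1-(2-hydroxy-5-methoxy-3,6-dioxocyclohexa-1,4-dien-1-yl)pentadecan-2-yl acetate, via diacetate 17 (not isolated)
Conditions: Ac2O, pyridine, DMAP (cat.), CH2Cl2, 0 °C → rt; then MeOH, rt
Reagents that add atoms: acetic anhydride, CC(=O)OC(C)=O
Why: Ac2O with DMAP acetylates both hydroxyls (nucleophilic catalysis of acyl transfer), and the quinone enol acetate of 17, a vinylogous mixed anhydride, should then be methanolysed selectively by MeOH with the DMAP already present while the secondary alkyl acetate is inert, so the target results with its stereocentre untouched.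

**Compound list**

1 | (R)-epichlorohydrin, (2R)-2-(chloromethyl)oxirane | ClC[C@H]1CO1 | starting material
2 | dodecylmagnesium bromide | CCCCCCCCCCCC[Mg]Br | starting material
3 | (2R)-1-chloropentadecan-2-ol | CCCCCCCCCCCCC[C@@H](O)CCl | intermediate
4 | (2R)-2-tridecyloxirane | CCCCCCCCCCCCC[C@@H]1CO1 | intermediate
5 | 4-acetylmorpholine | CC(=O)N1CCOCC1 | starting material
6 | (4R)-4-hydroxy-1-(morpholin-4-yl)heptadecan-1-one | CCCCCCCCCCCCC[C@H](CCC(=O)N1CCOCC1)O | intermediate
7 | (4R)-4-[(tert-butyldimethylsilyl)oxy]-1-(morpholin-4-yl)heptadecan-1-one | CCCCCCCCCCCCC[C@H](CCC(=O)N1CCOCC1)O[Si](C)(C)C(C)(C)C | intermediate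
8 | methyl vinyl ether (methoxyethene) | COC=C | starting material
9 | (6R)-6-[(tert-butyldimethylsilyl)oxy]-2-methoxynonadec-1-en-3-one | CCCCCCCCCCCCC[C@H](CCC(=O)C(=C)OC)O[Si](C)(C)C(C)(C)C | intermediate
10 | ethyl 1,3-dithiane-2-carboxylate | CCOC(=O)C1SCCCS1 | starting material
11 | Michael adduct, ethyl 2-[(6R)-6-[(tert-butyldimethylsilyl)oxy]-2-methoxy-3-oxononadecyl]-1,3-dithiane-2-carboxylate (present as its potassium enolate) | CCCCCCCCCCCCC[C@H](CCC(=O)C(OC)CC1(SCCCS1)C(=O)OCC)O[Si](C)(C)C(C)(C)C | intermediate
12 | 8-[(2R)-2-[(tert-butyldimethylsilyl)oxy]pentadecyl]-10-methoxy-1,5-dithiaspiro[5.5]undecane-7,9-dione | CCCCCCCCCCCCC[C@H](CC1C(=O)C(OC)CC2(SCCCS2)C1=O)O[Si](C)(C)C(C)(C)C | intermediate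
13 | trione, 3-[(2R)-2-[(tert-butyldimethylsilyl)oxy]pentadecyl]-5-methoxycyclohexane-1,2,4-trione | CCCCCCCCCCCCC[C@H](CC1C(=O)C(OC)CC(=O)C1=O)O[Si](C)(C)C(C)(C)C | intermediate
14 | benzenetriol, 3-[(2R)-2-[(tert-butyldimethylsilyl)oxy]pentadecyl]-5-methoxybenzene-1,2,4-triol | CCCCCCCCCCCCC[C@H](Cc1c(O)c(O)cc(OC)c1O)O[Si](C)(C)C(C)(C)C | intermediate
15 | 3-[(2R)-2-[(tert-butyldimethylsilyl)oxy]pentadecyl]-2-hydroxy-5-methoxycyclohexa-2,5-diene-1,4-dione | CCCCCCCCCCCCC[C@H](CC1=C(O)C(=O)C=C(OC)C1=O)O[Si](C)(C)C(C)(C)C | intermediate
16 | 2-hydroxy-3-[(2R)-2-hydroxypentadecyl]-5-methoxycyclohexa-2,5-diene-1,4-dione | CCCCCCCCCCCCC[C@H](CC1=C(O)C(=O)C=C(OC)C1=O)O | intermediate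
17 | diacetate, 2-[(2R)-2-(acetyloxy)pentadecyl]-4-methoxy-3,6-dioxocyclohexa-1,4-dien-1-yl acetate | CCCCCCCCCCCCC[C@H](CC1=C(OC(C)=O)C(=O)C=C(OC)C1=O)OC(C)=O | intermediate
18 | (2R)-1-(2-hydroxy-5-methoxy-3,6-dioxocyclohexa-1,4-dien-1-yl)pentadecan-2-yl acetate | CCCCCCCCCCCCC[C@H](CC1=C(O)C(=O)C=C(OC)C1=O)OC(C)=O | target

**Summary**

Total step count: 9. Longest linear sequence: 9 steps (1 → 18).

Steps most likely to fail:

Step 6. The Michael addition may revert, the rearranged enolate may fail to acylate the hindered ester so that no ring closes, or the enone may oligomerise under base. Fallback, setting out from 4 and coming back at 18 (it replaces steps 3 to 9 and brings the ring in as an arene): 1,2,4,5-tetramethoxybenzene is lithiated (n-BuLi, THF, 0 °C) and the aryllithium opens 4 at its CH2 with BF3·OEt2 at −78 °C, which should give (2R)-1-(2,3,5,6-tetramethoxyphenyl)pentadecan-2-ol F1. Acetylation (Ac2O, pyridine, DMAP) should give (2R)-1-(2,3,5,6-tetramethoxyphenyl)pentadecan-2-yl acetate F2. Oxidative demethylation with (NH4)2Ce(NO3)6 in MeCN/H2O at 0 °C should give (2R)-1-(2,5-dimethoxy-3,6-dioxocyclohexa-1,4-dien-1-yl)pentadecan-2-yl acetate F3. Brief acid hydrolysis (HClO4, dioxane, rt) of the twisted methoxy group next to the side chain, a known selectivity for 3-alkyl-2,5-dimethoxybenzoquinones, should then give 18, the secondary acetate being expected to survive the short exposure.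

Step 7. Methanol may be lost by β-elimination from the trione before it aromatises, or the enolised diketone may be mercurated or over-oxidised during thioketal cleavage. Fallback, setting out from 12 and coming back at 15 (the ring double bond is put in before the thioketal is removed): the dianion of 12 (LiN(iPr)2, 2.2 equiv, THF, −78 °C) is selenenylated with PhSeCl at the methoxy-bearing ring carbon, which should give 8-[(2R)-2-[(tert-butyldimethylsilyl)oxy]pentadecyl]-10-methoxy-10-(phenylselanyl)-1,5-dithiaspiro[5.5]undecane-7,9-dione F4. Oxidation (H2O2, pyridine, CH2Cl2, 0 °C) and selenoxide syn-elimination should give the quinone mono(dithioketal) 8-[(2R)-2-[(tert-butyldimethylsilyl)oxy]pentadecyl]-7-hydroxy-10-methoxy-1,5-dithiaspiro[5.5]undeca-7,10-dien-9-one F5, in which the methoxy group already sits on an sp2 carbon and the ring is at the quinone oxidation level. Hg(ClO4)2/CaCO3 in aqueous THF should then give 15 directly, with neither tautomerisation nor oxidation needed.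

Step 8. The freed carbinol may attack the neighbouring vinylogous acid carbon under acid and close a dihydrofuran ring, or fluoride may cleave the vinylogous methyl ester. Fallback, setting out from 15 and coming back at 17 (the carbinol is never set free): Ac2O with catalytic Cu(OTf)2 in CH2Cl2 at 0 °C, a known direct exchange of a silyl ether for an acetate, should also acetylate the quinone hydroxyl and so give diacetate 17. The reaction is kept cold and short to avoid 1,4-addition of Ac2O to the quinone. The route is re-entered at 17, whose enol acetate is methanolysed as in step 9; no new compound is made (F0).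

**Further compounds**

F1 | step 6 | (2R)-1-(2,3,5,6-tetramethoxyphenyl)pentadecan-2-ol | CCCCCCCCCCCCC[C@H](Cc1c(OC)c(OC)cc(OC)c1OC)O
F2 | step 6 | (2R)-1-(2,3,5,6-tetramethoxyphenyl)pentadecan-2-yl acetate | CCCCCCCCCCCCC[C@H](Cc1c(OC)c(OC)cc(OC)c1OC)OC(C)=O
F3 | step 6 | (2R)-1-(2,5-dimethoxy-3,6-dioxocyclohexa-1,4-dien-1-yl)pentadecan-2-yl acetate | CCCCCCCCCCCCC[C@H](CC1=C(OC)C(=O)C=C(OC)C1=O)OC(C)=O
F4 | step 7 | 8-[(2R)-2-[(tert-butyldimethylsilyl)oxy]pentadecyl]-10-methoxy-10-(phenylselanyl)-1,5-dithiaspiro[5.5]undecane-7,9-dione | CCCCCCCCCCCCC[C@H](CC1C(=O)C(OC)([Se]c2ccccc2)CC3(SCCCS3)C1=O)O[Si](C)(C)C(C)(C)C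
F5 | step 7 | 8-[(2R)-2-[(tert-butyldimethylsilyl)oxy]pentadecyl]-7-hydroxy-10-methoxy-1,5-dithiaspiro[5.5]undeca-7,10-dien-9-one | CCCCCCCCCCCCC[C@H](CC1=C(O)C2(SCCCS2)C=C(OC)C1=O)O[Si](C)(C)C(C)(C)C
F0 | step 8 | none | none
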